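A direct plan would start from the intact flavone apigenin A1, benzylate O7 and O4' and iodinate C6 to give the 6-iodoflavone A2, attach the side chain by a stereospecific Suzuki–Miyaura coupling with the secondary benzylic trifluoroborate A3 (from benzyl cinnamate by asymmetric conjugate borylation with CuCl, a chiral bisphosphine and B2pin2), and then hydrogenolyse. Its weakest steps would be:
- the coupling, because a secondary alkylboron would have to transmetalate with clean inversion onto a di-ortho-oxygenated arylpalladium intermediate and then escape β-hydride elimination;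
- the iodination, because C8 and C3 would compete with C6;
- the borylation, because its enantioselectivity would need upgrading by crystallisation.

The new route reads the target as 3-phenylglutaric acid whose second CH2–CO2H arm is buried in ring A as C6–C7. The stereocentre is therefore set on the open-chain diacid, by enantiotopic-group-selective methanolysis of the prochiral anhydride, and ring A is built last on a finished ring C: the lateral carbanion of a 2-methyl-4-pyranone-3-carboxylate is acylated by the hemiester (C7–C8) and the ketone then closes onto the pyranone ester (C5–C6), the 1,3-dioxygenation of C5 and C7 arising from the two ester carbonyls. The 6-position is fixed by construction, so the hindered alkyl–aryl coupling, the flavone iodination and the boron stereocentre all disappear.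

Key step: step 4

Assumption: (DHQD)2AQN is taken to give the (S)-hemiester 2; if its sense of induction is the opposite, the pseudo-enantiomeric (DHQ)2AQN is used and nothing else changes.
Lithium and magnesium salts of numbered compounds that form in the flask are not numbered separately.

Step 1
Reactants: 1 3-phenylglutaric anhydride (4-phenyloxane-2,6-dione)
Product: 2 (3S)-5-methoxy-5-oxo-3-phenylpentanoic acid
Conditions: MeOH (10 equiv), (DHQD)2AQN (20 mol%), Et2O, −40 °C; 1 M HCl extraction (catalyst recovered)
Reagents that add atoms: methanol, CO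
Why: Cinchona-alkaloid (general-base) catalysed alcoholysis of a prochiral cyclic anhydride, in which the quinuclidine nitrogen delivers methanol to one of the two enantiotopic carbonyl groups, so C3 is fixed as (S) by enantiotopic-group selection; crystallisation of the hemiester or of its 1-phenylethylammonium salt should raise the optical purity if needed.

Step 2
Reactants: 3 1-(benzyloxy)-4-ethynylbenzene
Product: 4 3-[4-(benzyloxy)phenyl]prop-2-ynoic acid
Conditions: n-BuLi (1.05 equiv), THF, −78 °C; CO2 (excess), −78 °C to rt; 1 M HCl
Reagents that add atoms: carbon dioxide, O=C=O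
Why: Carboxylation of a lithium acetylide, the terminal alkyne C–H being the only acidic site and the acetylide adding once to CO2.

Step 3
Reactants: 4 3-[4-(benzyloxy)phenyl]prop-2-ynoic acid; 5 methyl acetoacetate (1.1 equiv)
Product: 8 methyl 6-[4-(benzyloxy)phenyl]-2-methyl-4-oxo-4H-pyran-3-carboxylate, via ynoyl chloride 6 (not isolated), via acylated keto ester 7 (not isolated)
Conditions: (COCl)2 (1.2 equiv), DMF (cat.), CH2Cl2, 0 °C to rt, evaporate; then 5, MgCl2 (1.1 equiv), pyridine (2.5 equiv), CH2Cl2, 0 °C to rt; 1 M HCl wash; then TsOH·H2O (5 mol%), CH2Cl2, rt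
Reagents that add atoms: none
Why: Magnesium-chelate-controlled C-acylation of a β-keto ester by an acid chloride gives the enolised tricarbonyl compound 7, whose acetyl enol oxygen then adds 6-endo-dig to the ynone (acid-catalysed oxa-Michael cyclisation of an acetylenic β-diketone), closing the 4-pyranone with the methyl and ester groups on adjacent carbons.

Step 4
Reactants: 8 methyl 6-[4-(benzyloxy)phenyl]-2-methyl-4-oxo-4H-pyran-3-carboxylate; 2 (3S)-5-methoxy-5-oxo-3-phenylpentanoic acid (1.5 equiv)
Product: 10 (3R)-3-{2-[4-(benzyloxy)phenyl]-5,7-dihydroxy-4-oxo-4H-chromen-6-yl}-3-phenylpropanoic acid, via keto acid 9 (not isolated)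
Conditions: 8, LiN(SiMe3)2 (2.2 equiv), THF, −78 °C; Li salt of 2 (from 2 and LiN(SiMe3)2, 1.5 equiv), −78 to 0 °C; then LiN(i-Pr)2 (2.5 equiv), −78 to 25 °C; cold 1 M HCl
Reagents that add atoms: none
Why: The 2-methyl group of 8 (C8 of the target) is γ to both the C4 carbonyl and the C3 ester, so LiN(SiMe3)2 should remove only this proton, and the dienolate attacks through carbon the one electrophilic carbonyl of the lithium salt of 2, its methyl ester (Claisen condensation, C7–C8), the carboxylate arm being inert. The ketone 9 is held as its C8 enolate; LiN(i-Pr)2 then removes a C6 proton and this more reactive end of the dianion adds to the neighbouring pyranone ester (Dieckmann condensation, C5–C6, 6-(enolendo)-exo-trig), after which loss of methoxide and enolisation give the aromatic 5,7-diol of ring A. The closest known reactions are the lateral-carbanion acylation of 2-methyl-4-pyranones by esters and toluate-anion annulations of the Staunton–Weinreb type, in which an ortho ester closes a new phenolic ring. No stereocentre is formed: C3 of 2 becomes the diarylmethine carbon unchanged, it is never α to a carbonyl, and the hemiester is kept as its salt at or below 25 °C so that it cannot revert to the achiral anhydride. The selectivities needed are: arm selectivity, secured by the ester/carboxylate difference; C- over O-closure, secured because the lithium enolate of 9 should not lactonise at or below 0 °C whereas its dianion closes through carbon and aromatisation is irreversible; and 6- over 8-substitution, secured because the O1–C8a bond already exists in 8 and attack at C4 would give a bridged ring.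

Step 5
Reactants: 10 (3R)-3-{2-[4-(benzyloxy)phenyl]-5,7-dihydroxy-4-oxo-4H-chromen-6-yl}-3-phenylpropanoic acid
Product: 11 (3R)-3-[5,7-dihydroxy-2-(4-hydroxyphenyl)-4-oxo-4H-chromen-6-yl]-3-phenylpropanoic acid (target)
Conditions: H2 (1 atm), 10% Pd/C, THF/MeOH 1:1, rt
Reagents that add atoms: none
Why: Catalytic hydrogenolysis of the aryl benzyl ether under neutral conditions should leave the diarylmethine C–H bond and the pyranone double bond untouched at 1 atm and, being acid-free, should not lactonise the hydroxy acid.

**Compound list**
1 | 3-phenylglutaric anhydride (4-phenyloxane-2,6-dione) | O=C1CC(c2ccccc2)CC(=O)O1 | starting material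
2 | (3S)-5-methoxy-5-oxo-3-phenylpentanoic acid | COC(=O)C[C@@H](c1ccccc1)CC(=O)O | intermediate
3 | 1-(benzyloxy)-4-ethynylbenzene | C#Cc1ccc(OCc2ccccc2)cc1 | starting material
4 | 3-[4-(benzyloxy)phenyl]prop-2-ynoic acid | OC(=O)C#Cc1ccc(OCc2ccccc2)cc1 | intermediate
5 | methyl acetoacetate (methyl 3-oxobutanoate) | COC(=O)CC(C)=O | starting material
6 | 3-[4-(benzyloxy)phenyl]prop-2-ynoyl chloride (not isolated) | ClC(=O)C#Cc1ccc(OCc2ccccc2)cc1 | intermediate
7 | methyl 2-acetyl-5-[4-(benzyloxy)phenyl]-3-oxopent-4-ynoate (not isolated) | COC(=O)C(C(C)=O)C(=O)C#Cc1ccc(OCc2ccccc2)cc1 | intermediate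
8 | methyl 6-[4-(benzyloxy)phenyl]-2-methyl-4-oxo-4H-pyran-3-carboxylate | COC(=O)c1c(C)oc(-c2ccc(OCc3ccccc3)cc2)cc1=O | intermediate
9 | (3R)-6-{6-[4-(benzyloxy)phenyl]-3-(methoxycarbonyl)-4-oxo-4H-pyran-2-yl}-5-oxo-3-phenylhexanoic acid (not isolated) | OC(=O)C[C@H](c1ccccc1)CC(=O)Cc1oc(-c2ccc(OCc3ccccc3)cc2)cc(=O)c1C(=O)OC | intermediate
10 | (3R)-3-{2-[4-(benzyloxy)phenyl]-5,7-dihydroxy-4-oxo-4H-chromen-6-yl}-3-phenylpropanoic acid | OC(=O)C[C@H](c1ccccc1)c1c(O)cc2oc(-c3ccc(OCc4ccccc4)cc3)cc(=O)c2c1O | intermediate
11 | (3R)-3-[5,7-dihydroxy-2-(4-hydroxyphenyl)-4-oxo-4H-chromen-6-yl]-3-phenylpropanoic acid | O=C(O)C[C@H](c1ccccc1)c1c(O)cc2oc(-c3ccc(O)cc3)cc(=O)c2c1O | target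

Total step count: 5. Longest linear sequence: 4 steps (steps 2 to 5).

Steps most likely to fail:

1. Step 4. The stabilised lateral carbanion may acylate the ester of a carboxylate salt too slowly, so that proton exchange and self-condensation take over, or the ketone enolate may close through oxygen and stall as an enol lactone. The fallback would set out from 2 and come back at 10, using an activated acyl donor and a protected second arm. The free acid of 2 would be tert-butylated with tert-butyl 2,2,2-trichloroacetimidate to the mixed diester 1-tert-butyl 5-methyl (3R)-3-phenylpentanedioate F1. Its methyl ester would be saponified selectively with LiOH to (3R)-5-tert-butoxy-5-oxo-3-phenylpentanoic acid F2, which would be activated with 1,1'-carbonyldiimidazole as tert-butyl (3R)-5-(1H-imidazol-1-yl)-5-oxo-3-phenylpentanoate F3. Lithiated 8 would be acylated by this acyl imidazole at −78 °C and the dianion closed with LiN(i-Pr)2 to tert-butyl (3R)-3-{2-[4-(benzyloxy)phenyl]-5,7-dihydroxy-4-oxo-4H-chromen-6-yl}-3-phenylpropanoate F4, and brief treatment with CF3CO2H would unmask this ester to 10.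

2. Step 1. The enantiotopic-group selectivity may be low or reversed, or be eroded by uncatalysed background methanolysis. The fallback would set out from 1 and come back at 2: acid-catalysed methanolysis (MeOH, H2SO4) would give dimethyl 3-phenylpentanedioate F5, and one of its two enantiotopic ester groups would be hydrolysed by a hydrolase (pig liver esterase, α-chymotrypsin or Candida antarctica lipase B, whichever proves (S)-selective).

3. Step 3. The keto ester may be acylated on oxygen, chloride or pyridine may add across the ynoyl chloride, or the cyclisation may go through the wrong oxygen or in the 5-exo mode. The fallback would set out from 5 and come back at 8: C-acylation under the same MgCl2/pyridine conditions with (2E)-3-[4-(benzyloxy)phenyl]prop-2-enoyl chloride F6, itself from commercial 4-(benzyloxy)cinnamic acid and (COCl)2, would give methyl (4E)-2-acetyl-5-[4-(benzyloxy)phenyl]-3-oxopent-4-enoate F7, and oxidative cyclisation with catalytic I2 in DMSO at 110 °C, as in the conversion of 2'-hydroxychalcones into flavones, would close and dehydrogenate it to 8.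

Further compounds
F1 | step 4 | 1-tert-butyl 5-methyl (3R)-3-phenylpentanedioate | COC(=O)C[C@@H](c1ccccc1)CC(=O)OC(C)(C)C
F2 | step 4 | (3R)-5-tert-butoxy-5-oxo-3-phenylpentanoic acid | OC(=O)C[C@@H](c1ccccc1)CC(=O)OC(C)(C)C
F3 | step 4 | tert-butyl (3R)-5-(1H-imidazol-1-yl)-5-oxo-3-phenylpentanoate | O=C(C[C@@H](c1ccccc1)CC(=O)OC(C)(C)C)n1ccnc1
F4 | step 4 | tert-butyl (3R)-3-{2-[4-(benzyloxy)phenyl]-5,7-dihydroxy-4-oxo-4H-chromen-6-yl}-3-phenylpropanoate | CC(C)(C)OC(=O)C[C@H](c1ccccc1)c1c(O)cc2oc(-c3ccc(OCc4ccccc4)cc3)cc(=O)c2c1O
F5 | step 1 | dimethyl 3-phenylpentanedioate | COC(=O)CC(c1ccccc1)CC(=O)OC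
F6 | step 3 | (2E)-3-[4-(benzyloxy)phenyl]prop-2-enoyl chloride | O=C(Cl)/C=C/c1ccc(OCc2ccccc2)cc1
F7 | step 3 | methyl (4E)-2-acetyl-5-[4-(benzyloxy)phenyl]-3-oxopent-4-enoate | COC(=O)C(C(C)=O)C(=O)/C=C/c1ccc(OCc2ccccc2)cc1
A1 | direct plan | apigenin | O=c1cc(-c2ccc(O)cc2)oc2cc(O)cc(O)c12
A2 | direct plan | 7-(benzyloxy)-2-[4-(benzyloxy)phenyl]-5-hydroxy-6-iodo-4H-chromen-4-one | O=c1cc(-c2ccc(OCc3ccccc3)cc2)oc2cc(OCc3ccccc3)c(I)c(O)c12
A3 | direct plan | potassium (S)-[3-(benzyloxy)-3-oxo-1-phenylpropyl]trifluoroborate | [K+].O=C(OCc1ccccc1)C[C@@H](c1ccccc1)[B-](F)(F)F
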